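C1 is the ester carbonyl, C2 its CH2, and C3–C4–C5 are the carbons of the 1,2-dioxolane (O–O bridging C3 and C5). C6–C20 is the side chain on C5.
The retrosynthesis cuts C14=C15 (Julia–Kocienski), then C12=C13 and C6–C7 (two Wittig reactions, the C6=C7 alkene being saturated afterwards). It then cuts C3–O, C2–C1 and C1–OMe together, and last C5–OOH and C3–C4.
Ring carbon C3 is fully substituted (CH3, C4, ring O, C2) and C2 bears only the ester carbon. A metal placed on C2 as the dioxolane closes therefore finds no β-hydrogen, and carbonylation is its only exit.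
In the forward direction C3–C4 is made first and the C5 hydroperoxide next. The only ring and the ester arm then form in one operation, and the chain grows outward from C6 to C12, C14 and C20.
C5 derives from (R)-2-methylglycidol with one inversion in the perhydrolysis, and C3 is induced by C5 during ring closure. The 12E and 14E alkenes come from the olefinations, and 17Z is bought with (Z)-hex-3-en-1-ol.

Key step: step 6

Assumption: the perhydrolysis of step 4 is taken to run with inversion at C5, as acid-promoted openings of 2,2-dialkyl cyclic ethers by H2O2 normally do, and this fixes the choice of the (R)-glycidol. The two organopalladium intermediates are drawn with the chloride ligand only.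

Step 1
Reactants: 1 (R)-2-methylglycidol
Product: 2 (S)-2-methylglycidyl tosylate, (2S)-(2-methyloxiran-2-yl)methyl 4-methylbenzenesulfonate
Conditions: TsCl, Et3N, DMAP (cat.), CH2Cl2, 0 °C
Reagents that add atoms: 4-toluenesulfonyl chloride, Cc1ccc(cc1)S(=O)(=O)Cl
Why: O-sulfonylation of the primary alcohol touches no bond of the quaternary epoxide carbon (R to S is only a change of CIP ranking) and makes the future C6 an electrophilic carbon.

Step 2
Reactants: 2 (S)-2-methylglycidyl tosylate; 3 isopropenylmagnesium bromide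
Product: 4 (2S)-2-hydroxy-2,4-dimethylpent-4-en-1-yl 4-methylbenzenesulfonate
Conditions: CuI (10 mol %), THF, −40 → −20 °C; aq NH4Cl
Reagents that add atoms: isopropenylmagnesium bromide 3, C=C(C)[Mg]Br
Why: In this copper-catalysed Grignard opening of a glycidyl sulfonate the strained epoxide CH2 should react faster than the neopentyl-type tosylate, forming C3–C4 without touching the stereocentre.

Step 3
Reactants: 4 (2S)-2-hydroxy-2,4-dimethylpent-4-en-1-yl 4-methylbenzenesulfonate
Product: 5 (2S)-2-methyl-2-(2-methylprop-2-en-1-yl)oxirane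
Conditions: K2CO3, MeOH, 0 °C → rt; extraction into Et2O, the volatile product kept in solution
Reagents that add atoms: none
Why: Intramolecular Williamson etherification (3-exo-tet) by the tertiary alkoxide on CH2OTs moves the epoxide to C5–C6 with the C5–O bond retained.

Step 4
Reactants: 5 (2S)-2-methyl-2-(2-methylprop-2-en-1-yl)oxirane
Product: 6 (2R)-2-hydroperoxy-2,4-dimethylpent-4-en-1-ol
Conditions: H3PMo12O40 (3 mol %), anhydrous H2O2 in Et2O (ca. 10 equiv), 0 °C → rt
Reagents that add atoms: hydrogen peroxide, OO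
Why: In this heteropolyacid-catalysed perhydrolysis of a 2,2-dialkyl epoxide, H2O2 enters at the tertiary carbon opposite the departing oxygen (borderline SN2), which should set C5–OOH with inversion (S epoxide to R hydroperoxide), and the excess of H2O2 keeps the product from opening a second epoxide.

Step 5
Reactants: 6 (2R)-2-hydroperoxy-2,4-dimethylpent-4-en-1-ol
Product: 8 (2R)-1-(tert-butyldiphenylsilyloxy)-2,4-dimethylpent-4-en-2-yl hydroperoxide, via bis-silyl peroxide 7 (not isolated)
Conditions: TBDPSCl (2.3 equiv), imidazole, DMF, 0 °C → rt; aqueous wash; crude in MeOH/THF, K2CO3 (0.2 equiv), 0 °C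
Reagents that add atoms: tert-butyl(chloro)diphenylsilane, CC(C)(C)[Si](Cl)(c1ccccc1)c2ccccc2
Why: Exhaustive silylation followed by base-catalysed methanolysis should cleave only the O–O–Si bond, because a peroxide anion leaves silicon far more readily than a primary alkoxide, as in the selective cleavage of aryl silyl ethers.

Step 6
Reactants: 8 (2R)-1-(tert-butyldiphenylsilyloxy)-2,4-dimethylpent-4-en-2-yl hydroperoxide; 9 carbon monoxide; 10 methanol
Product: 13 methyl 2-[(3R,5R)-5-(tert-butyldiphenylsilyloxymethyl)-3,5-dimethyl-1,2-dioxolan-3-yl]acetate, via alkylpalladium chloride 11 (not isolated), via acylpalladium chloride 12 (not isolated)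
Conditions: PdCl2(MeCN)2 (10 mol %), p-benzoquinone (1.5 equiv), CO (1 atm), MeOH/CH2Cl2 1:1, 0 °C → rt
Reagents that add atoms: carbon monoxide 9, [C-]#[O+]; methanol 10, CO
Why: Proposed new method: PdCl2(MeCN)2 binds the electron-rich 1,1-disubstituted alkene, the terminal oxygen of the C5 hydroperoxide attacks the internal carbon C3 anti to the metal, and the primary alkyl of divalent palladium 11, which sits on C2 next to quaternary C3 and has no β-hydrogen, inserts CO to give acyl 12, which methanol cleaves to ester 13 while p-benzoquinone returns zerovalent palladium to the divalent state. The closest known reaction types are the divalent-palladium cyclisation of unsaturated tertiary hydroperoxides to cyclic peroxides, which ends in β-hydride elimination, and the intramolecular alkoxy- or aryloxypalladation/methoxycarbonylation of 1,1-disubstituted alkenols, which builds the same O–C(CH3)–CH2CO2Me unit; the new element is a hydroperoxide nucleophile operating under CO. The single ring (O–O–C3–C4–C5) closes in the 5-exo-trig mode, the 6-endo alternative being disfavoured because it would place palladium on the tertiary carbon. The new stereocentre C3 is controlled by C5: in the envelope-like closing ring the substituents on C3 and C5 are 1,3-related, so the bulky CH2OTBDPS group should occupy the face opposite the CH2–Pd arm and share its face with the small C3 methyl, which is the required (3R,5R) relation, and the C3 epimer is to be removed by chromatography. The step also needs the O–O bond to survive and CO capture to outrun reversal of the peroxypalladation and intermolecular attack by methanol; to that end the medium contains no copper salt or phosphine, excess quinone keeps zerovalent palladium short-lived, the nucleophile is tethered, and the absence of hydrogen on C3 excludes ketone-forming oxidation.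

Step 7
Reactants: 13 methyl 2-[(3R,5R)-5-(tert-butyldiphenylsilyloxymethyl)-3,5-dimethyl-1,2-dioxolan-3-yl]acetate
Product: 14 methyl 2-[(3R,5R)-5-(hydroxymethyl)-3,5-dimethyl-1,2-dioxolan-3-yl]acetate
Conditions: TBAF/AcOH 1:1 (2 equiv), THF, 0 °C → rt
Reagents that add atoms: none
Why: Fluoride desilylation buffered with acetic acid keeps the medium free of alkoxide, so that neither retro-Michael opening of the β-peroxy ester nor Grob-type fragmentation of the β-peroxy alcohol should intervene.

Step 8
Reactants: 14 methyl 2-[(3R,5R)-5-(hydroxymethyl)-3,5-dimethyl-1,2-dioxolan-3-yl]acetate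
Product: 15 methyl 2-[(3R,5R)-5-formyl-3,5-dimethyl-1,2-dioxolan-3-yl]acetate
Conditions: Dess–Martin periodinane, CH2Cl2, 0 °C → rt
Reagents that add atoms: none
Why: Dess–Martin oxidation is metal-free and near neutral, dialkyl peroxides are inert to it, and the aldehyde on quaternary C5 can neither enolise nor epimerise.

Step 9
Reactants: 16 6-bromohexan-1-ol
Product: 17 (6-bromohexyloxy)(tert-butyl)dimethylsilane
Conditions: TBSCl, imidazole, CH2Cl2, 0 °C → rt
Reagents that add atoms: tert-butyl(chloro)dimethylsilane, CC(C)(C)[Si](C)(C)Cl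
Why: Standard silyl ether protection masks the future C12 oxygen, so that no alkoxide accompanies the ylide later.

Step 10
Reactants: 17 (6-bromohexyloxy)(tert-butyl)dimethylsilane
Product: 18 [6-(tert-butyldimethylsilyloxy)hexyl]triphenylphosphonium bromide
Conditions: PPh3, MeCN, reflux
Reagents that add atoms: triphenylphosphine, c1ccc(cc1)P(c2ccccc2)c3ccccc3
Why: SN2 quaternisation of triphenylphosphine by an unhindered primary bromide gives the salt, which is freed from residual phosphine by trituration before it meets the peroxide.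

Step 11
Reactants: 15 methyl 2-[(3R,5R)-5-formyl-3,5-dimethyl-1,2-dioxolan-3-yl]acetate; 18 [6-(tert-butyldimethylsilyloxy)hexyl]triphenylphosphonium bromide
Product: 20 methyl 2-[(3R,5R)-5-[(1Z)-7-(tert-butyldimethylsilyloxy)hept-1-en-1-yl]-3,5-dimethyl-1,2-dioxolan-3-yl]acetate, via phosphorus ylide 19 (not isolated)
Conditions: 18, NaN(SiMe3)2 (slight deficit), THF, −78 → 0 °C; then 15, −78 → 0 °C
Reagents that add atoms: none
Why: In this Wittig olefination the lithium-free non-stabilised ylide should add to the non-enolisable aldehyde through an oxaphosphetane without a free alkoxide, forming C6=C7 faster than it can attack the hindered O–O bond or enolise the ester, and the mainly Z geometry is irrelevant because the alkene is saturated next.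

Step 12
Reactants: 20 methyl 2-[(3R,5R)-5-[(1Z)-7-(tert-butyldimethylsilyloxy)hept-1-en-1-yl]-3,5-dimethyl-1,2-dioxolan-3-yl]acetate
Product: 21 methyl 2-[(3R,5S)-5-[7-(tert-butyldimethylsilyloxy)heptyl]-3,5-dimethyl-1,2-dioxolan-3-yl]acetate
Conditions: KO2CN=NCO2K (excess, in portions), AcOH, CH2Cl2/MeOH, 0 °C → rt
Reagents that add atoms: none
Why: Diimide reduction transfers two hydrogens concertedly to the C=C bond only and is the classical way to saturate unsaturated peroxides without O–O cleavage (R to S at C5 is a change of CIP ranking only).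

Step 13
Reactants: 21 methyl 2-[(3R,5S)-5-[7-(tert-butyldimethylsilyloxy)heptyl]-3,5-dimethyl-1,2-dioxolan-3-yl]acetate
Product: 22 methyl 2-[(3R,5S)-5-(7-hydroxyheptyl)-3,5-dimethyl-1,2-dioxolan-3-yl]acetate
Conditions: HF·pyridine, THF, 0 °C → rt
Reagents that add atoms: none
Why: Acidic fluoride desilylation of a primary silyl ether is fast and leaves the methyl ester and the ditertiary peroxide untouched.

Step 14
Reactants: 22 methyl 2-[(3R,5S)-5-(7-hydroxyheptyl)-3,5-dimethyl-1,2-dioxolan-3-yl]acetate
Product: 23 methyl 2-[(3R,5S)-3,5-dimethyl-5-(7-oxoheptyl)-1,2-dioxolan-3-yl]acetate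
Conditions: Dess–Martin periodinane, CH2Cl2, 0 °C → rt
Reagents that add atoms: none
Why: Dess–Martin oxidation stops at the C12 aldehyde and, as in step 8, is compatible with the peroxide.

Step 15
Reactants: 23 methyl 2-[(3R,5S)-3,5-dimethyl-5-(7-oxoheptyl)-1,2-dioxolan-3-yl]acetate; 24 (triphenylphosphoranylidene)acetaldehyde
Product: 25 methyl 2-[(3R,5S)-3,5-dimethyl-5-[(7E)-9-oxonon-7-en-1-yl]-1,2-dioxolan-3-yl]acetate
Conditions: 24 (1.2 equiv), toluene, 70 °C
Reagents that add atoms: (triphenylphosphoranylidene)acetaldehyde 24, O=CC=P(c1ccccc1)(c2ccccc2)c3ccccc3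
Why: The Wittig reaction of the stabilised formylmethylene ylide runs without added base, is E-selective at C12=C13, and is kept from a second homologation by limiting the ylide.

Step 16
Reactants: 26 (Z)-hex-3-en-1-ol
Product: 27 5-[(3Z)-hex-3-en-1-ylsulfanyl]-1-phenyl-1H-tetrazole
Conditions: 1-phenyl-1H-tetrazole-5-thiol, PPh3, DIAD, THF, 0 °C → rt
Reagents that add atoms: 1-phenyl-1H-tetrazole-5-thiol, Sc1nnnn1-c2ccccc2
Why: Mitsunobu thioetherification of a primary alcohol proceeds under neutral conditions that leave the Z alkene in place.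

Step 17
Reactants: 27 5-[(3Z)-hex-3-en-1-ylsulfanyl]-1-phenyl-1H-tetrazole
Product: 28 5-[(3Z)-hex-3-en-1-ylsulfonyl]-1-phenyl-1H-tetrazole
Conditions: (NH4)6Mo7O24·4H2O (10 mol %), 30 % aq H2O2, EtOH, 0 °C → rt
Reagents that add atoms: hydrogen peroxide, OO
Why: Molybdate-catalysed oxidation of sulfide to sulfone is much faster than epoxidation of an isolated disubstituted alkene.

Step 18
Reactants: 25 methyl 2-[(3R,5S)-3,5-dimethyl-5-[(7E)-9-oxonon-7-en-1-yl]-1,2-dioxolan-3-yl]acetate; 28 5-[(3Z)-hex-3-en-1-ylsulfonyl]-1-phenyl-1H-tetrazole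
Product: 30 methyl 2-[(3R,5S)-3,5-dimethyl-5-[(7E,9E,12Z)-pentadeca-7,9,12-trien-1-yl]-1,2-dioxolan-3-yl]acetate, via potassiated sulfone 29 (not isolated)
Conditions: 28, KN(SiMe3)2, DME, −60 °C; then 25, −60 → 0 °C
Reagents that add atoms: none
Why: In this Julia–Kocienski olefination the premetalated tetrazolyl sulfone adds 1,2 to the enal, and Smiles rearrangement with loss of SO2 and tetrazololate should give C14=C15 with the E geometry favoured by potassium in DME, while the homoallylic carbanion never conjugates with the 17Z alkene and is consumed by the aldehyde before it can enolise the ester.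

Compound list
1 | (R)-2-methylglycidol | OC[C@]1(C)CO1 | starting material
2 | (S)-2-methylglycidyl tosylate | Cc1ccc(cc1)S(=O)(=O)OC[C@]2(C)CO2 | intermediate
3 | isopropenylmagnesium bromide | C=C(C)[Mg]Br | starting material
4 | (2S)-2-hydroxy-2,4-dimethylpent-4-en-1-yl 4-methylbenzenesulfonate | Cc1ccc(cc1)S(=O)(=O)OC[C@](O)(C)CC(C)=C | intermediate
5 | (2S)-2-methyl-2-(2-methylprop-2-en-1-yl)oxirane | C=C(C)C[C@@]1(C)CO1 | intermediate
6 | (2R)-2-hydroperoxy-2,4-dimethylpent-4-en-1-ol | OC[C@@](OO)(C)CC(C)=C | intermediate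
7 | tert-butyldiphenylsilyl (2R)-1-(tert-butyldiphenylsilyloxy)-2,4-dimethylpent-4-en-2-yl peroxide | CC(C)(C)[Si](c1ccccc1)(c2ccccc2)OC[C@@](OO[Si](c3ccccc3)(c4ccccc4)C(C)(C)C)(C)CC(C)=C | intermediate
8 | (2R)-1-(tert-butyldiphenylsilyloxy)-2,4-dimethylpent-4-en-2-yl hydroperoxide | CC(C)(C)[Si](c1ccccc1)(c2ccccc2)OC[C@@](OO)(C)CC(C)=C | intermediate
9 | carbon monoxide | [C-]#[O+] | starting material
10 | methanol | CO | starting material
11 | chloro{[(3R,5R)-5-(tert-butyldiphenylsilyloxymethyl)-3,5-dimethyl-1,2-dioxolan-3-yl]methyl}palladium | CC(C)(C)[Si](c1ccccc1)(c2ccccc2)OC[C@@]3(C)C[C@](C)(C[Pd]Cl)OO3 | intermediate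
12 | chloro{[(3R,5R)-5-(tert-butyldiphenylsilyloxymethyl)-3,5-dimethyl-1,2-dioxolan-3-yl]acetyl}palladium | CC(C)(C)[Si](c1ccccc1)(c2ccccc2)OC[C@@]3(C)C[C@](C)(CC(=O)[Pd]Cl)OO3 | intermediate
13 | methyl 2-[(3R,5R)-5-(tert-butyldiphenylsilyloxymethyl)-3,5-dimethyl-1,2-dioxolan-3-yl]acetate | CC(C)(C)[Si](c1ccccc1)(c2ccccc2)OC[C@@]3(C)C[C@](C)(CC(=O)OC)OO3 | intermediate
14 | methyl 2-[(3R,5R)-5-(hydroxymethyl)-3,5-dimethyl-1,2-dioxolan-3-yl]acetate | OC[C@@]1(C)C[C@](C)(CC(=O)OC)OO1 | intermediate
15 | methyl 2-[(3R,5R)-5-formyl-3,5-dimethyl-1,2-dioxolan-3-yl]acetate | O=C[C@@]1(C)C[C@](C)(CC(=O)OC)OO1 | intermediate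
16 | 6-bromohexan-1-ol | OCCCCCCBr | starting material
17 | (6-bromohexyloxy)(tert-butyl)dimethylsilane | CC(C)(C)[Si](C)(C)OCCCCCCBr | intermediate
18 | [6-(tert-butyldimethylsilyloxy)hexyl]triphenylphosphonium bromide | CC(C)(C)[Si](C)(C)OCCCCCC[P+](c1ccccc1)(c2ccccc2)c3ccccc3.[Br-] | intermediate
19 | [6-(tert-butyldimethylsilyloxy)hexylidene]triphenylphosphorane | CC(C)(C)[Si](C)(C)OCCCCCC=P(c1ccccc1)(c2ccccc2)c3ccccc3 | intermediate
20 | methyl 2-[(3R,5R)-5-[(1Z)-7-(tert-butyldimethylsilyloxy)hept-1-en-1-yl]-3,5-dimethyl-1,2-dioxolan-3-yl]acetate | CC(C)(C)[Si](C)(C)OCCCCC/C=C\[C@@]1(C)C[C@](C)(CC(=O)OC)OO1 | intermediate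
21 | methyl 2-[(3R,5S)-5-[7-(tert-butyldimethylsilyloxy)heptyl]-3,5-dimethyl-1,2-dioxolan-3-yl]acetate | CC(C)(C)[Si](C)(C)OCCCCCCC[C@@]1(C)C[C@](C)(CC(=O)OC)OO1 | intermediate
22 | methyl 2-[(3R,5S)-5-(7-hydroxyheptyl)-3,5-dimethyl-1,2-dioxolan-3-yl]acetate | OCCCCCCC[C@@]1(C)C[C@](C)(CC(=O)OC)OO1 | intermediate
23 | methyl 2-[(3R,5S)-3,5-dimethyl-5-(7-oxoheptyl)-1,2-dioxolan-3-yl]acetate | O=CCCCCCC[C@@]1(C)C[C@](C)(CC(=O)OC)OO1 | intermediate
24 | (triphenylphosphoranylidene)acetaldehyde | O=CC=P(c1ccccc1)(c2ccccc2)c3ccccc3 | starting material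
25 | methyl 2-[(3R,5S)-3,5-dimethyl-5-[(7E)-9-oxonon-7-en-1-yl]-1,2-dioxolan-3-yl]acetate | O=C/C=C/CCCCCC[C@@]1(C)C[C@](C)(CC(=O)OC)OO1 | intermediate
26 | (Z)-hex-3-en-1-ol | CC/C=C\CCO | starting material
27 | 5-[(3Z)-hex-3-en-1-ylsulfanyl]-1-phenyl-1H-tetrazole | CC/C=C\CCSc1nnnn1-c2ccccc2 | intermediate
28 | 5-[(3Z)-hex-3-en-1-ylsulfonyl]-1-phenyl-1H-tetrazole | CC/C=C\CCS(=O)(=O)c1nnnn1-c2ccccc2 | intermediate
29 | potassium salt of sulfone 28 (carbanion at C15) | CC/C=C\C[CH-]S(=O)(=O)c1nnnn1-c2ccccc2.[K+] | intermediate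
30 | methyl 2-[(3R,5S)-3,5-dimethyl-5-[(7E,9E,12Z)-pentadeca-7,9,12-trien-1-yl]-1,2-dioxolan-3-yl]acetate | CC/C=C\C/C=C/C=C/CCCCCC[C@@]1(C)C[C@](C)(CC(=O)OC)OO1 | target

Total step count: 18.
Longest linear sequence: 14 steps from (R)-2-methylglycidol (steps 1–8, 11–15 and 18).

Steps most likely to fail

**Step 6.**
- The peroxypalladation may revert before CO is taken up.
- The hydroperoxide may be consumed as an oxidant for CO or for zerovalent palladium.
- The O–O bond of the β-peroxyalkylpalladium may break heterolytically.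
- The facial discrimination at C3 may be weak.

The fallback uses known chemistry, sets out from 8 and returns at 13. Compound 8 is capped with 2-methoxypropene and PPTS in CH2Cl2 as the 2-methoxyprop-2-yl peroxide F1. Ozonolysis (O3, CH2Cl2, −78 °C, then Me2S) cleaves the methallyl alkene to the methyl ketone F2. Catalytic TsOH in MeOH removes the cap, the freed hydroperoxide closes on the ketone, and exchange with the solvent gives the 3-methoxy-1,2-dioxolane F3 as both C3 epimers. TiCl4 in CH2Cl2 at −78 °C then mediates displacement of the methoxy group by tert-butyl[(1-methoxyvinyl)oxy]dimethylsilane. This is an SN1-type substitution at a planar C3, and the nucleophile should enter anti to the silyloxymethyl group, giving 13. Here the ring closes by ketalisation and the arm is attached through C2–C3.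

**Step 4.** Partial ionisation at the tertiary carbon may erode the configurational purity of C5.

The fallback sets out from 8 and returns to 8, and it replaces reliance on stereospecific substitution by a resolution. Compound 8 of reduced purity is added (PPTS, CH2Cl2) to the isopropenyl ether of (1R,2S)-2-phenylcyclohexanol F4. F4 is obtained from the commercial alcohol and 2-methoxypropene by Hg(OAc)2-catalysed ether exchange. The addition creates no new stereocentre and gives the perketal of the R hydroperoxide F5 beside the perketal of the S hydroperoxide F6. The two are separated by chromatography, and AcOH/THF/H2O at rt then releases enantiopure 8 from F5.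

**Step 18.**
- The E/Z discrimination at C14=C15 may be insufficient with a conjugated aldehyde.
- The base may enolise the ester, with transient ring opening and loss of the C3 configuration.

The fallback sets out from 23 and 26, returns at 30, and closes the diene at C12=C13 instead, so that step 15 is dropped.
- Compound 26 is oxidised with Dess–Martin periodinane to (Z)-hex-3-enal F7.
- F7 is trapped in the same flask with Ph3P=CHCO2Et as ethyl (2E,5Z)-octa-2,5-dienoate F8.
- Reduction with iBu2AlH in CH2Cl2 at −78 °C gives (2E,5Z)-octa-2,5-dien-1-ol F9.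
- Appel bromination (CBr4, PPh3) gives (2E,5Z)-1-bromoocta-2,5-diene F10.
- Arbuzov reaction with P(OEt)3 gives diethyl [(2E,5Z)-octa-2,5-dien-1-yl]phosphonate F11.
- Horner–Wadsworth–Emmons olefination of 23 with F11 (LiN(SiMe3)2, THF, −78 °C → rt) should deliver the E,E-diene of 30.

Further compounds
F1 | step 6 | tert-butyl{[(2R)-2-[(2-methoxypropan-2-yl)peroxy]-2,4-dimethylpent-4-en-1-yl]oxy}diphenylsilane | CC(C)(C)[Si](c1ccccc1)(c2ccccc2)OC[C@@](OOC(C)(C)OC)(C)CC(C)=C
F2 | step 6 | (4R)-5-(tert-butyldiphenylsilyloxy)-4-[(2-methoxypropan-2-yl)peroxy]-4-methylpentan-2-one | CC(C)(C)[Si](c1ccccc1)(c2ccccc2)OC[C@@](OOC(C)(C)OC)(C)CC(C)=O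
F3 | step 6 | (5R)-5-(tert-butyldiphenylsilyloxymethyl)-3-methoxy-3,5-dimethyl-1,2-dioxolane (both C3 epimers) | CC(C)(C)[Si](c1ccccc1)(c2ccccc2)OC[C@@]3(C)CC(C)(OC)OO3
F4 | step 4 | (1R,2S)-2-phenylcyclohexyl prop-1-en-2-yl ether | C=C(C)O[C@@H]1CCCC[C@H]1c2ccccc2
F5 | step 4 | perketal of (R)-8 with F4 | CC(C)(C)[Si](c1ccccc1)(c2ccccc2)OC[C@@](OOC(C)(C)O[C@@H]3CCCC[C@H]3c4ccccc4)(C)CC(C)=C
F6 | step 4 | perketal of the (S) enantiomer of 8 with F4 | CC(C)(C)[Si](c1ccccc1)(c2ccccc2)OC[C@](OOC(C)(C)O[C@@H]3CCCC[C@H]3c4ccccc4)(C)CC(C)=C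
F7 | step 18 | (Z)-hex-3-enal | CC/C=C\CC=O
F8 | step 18 | ethyl (2E,5Z)-octa-2,5-dienoate | CC/C=C\C/C=C/C(=O)OCC
F9 | step 18 | (2E,5Z)-octa-2,5-dien-1-ol | CC/C=C\C/C=C/CO
F10 | step 18 | (2E,5Z)-1-bromoocta-2,5-diene | CC/C=C\C/C=C/CBr
F11 | step 18 | diethyl [(2E,5Z)-octa-2,5-dien-1-yl]phosphonate | CC/C=C\C/C=C/CP(=O)(OCC)OCC
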